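Ring A is assembled by a rhodium-catalysed five-plus-one carbonylation of a 3-acyloxy-1,4-enyne. The step exploits the meta-dioxygenation of ring A with unlike oxygens: the ester migrates from the future C2 to C3 while CO becomes C5 as a free phenol, so C3–O and C5–O are differentiated from the start, and the C1 chain and ring B at C2 arrive on adjacent carbons. One operation forms C4–C5, C5–C6 and the aromatic ring. The precursor is a tertiary ethynyl carbinol pivalate that carries benzylated ring B on the carbinol carbon and a 1,1-disubstituted alkene bearing the two-carbon chain to benzylated ring C.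

Key step: step 7

Assumption: the biaryl axis of the target is taken as freely rotating, so the target is achiral; the carbinol compounds 9, 12, 14 and 15 are racemic and are written without stereodescriptors.

Design of the precursor: the migrating ester is a pivalate. It is the poorer leaving group at a carbon that is tertiary, benzylic, allylic and propargylic, and its carbonyl oxygen is the more electron-rich partner for the 1,2-shift. In the product it should not pass to the neighbouring phenoxide during methylation. Benzyl ethers protect rings B and C because they tolerate the alkenyllithium, Grignard, carbonylation and methoxide steps and are removed together at the end.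

Step 1
Reactants: 1 2,5-dihydroxybenzaldehyde; 2 benzyl bromide
Product: 3 2,5-bis(benzyloxy)benzaldehyde
Conditions: BnBr (2.4 equiv), K2CO3 (3 equiv), DMF, 60 °C
Reagents that add atoms: benzyl bromide, BrCc1ccccc1
Why: Williamson ether synthesis, in which both phenoxides (the chelated ortho one included) are benzylated in warm DMF while the non-enolizable aldehyde is untouched.

Step 2
Reactants: 4 1-(benzyloxy)-3-(chloromethyl)benzene; 5 2,3-dibromopropene
Product: 7 1-(benzyloxy)-3-(3-bromobut-3-en-1-yl)benzene, via 3-(benzyloxy)benzylmagnesium chloride 6 (not isolated)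
Conditions: Mg, Et2O, 0 → 23 °C (slow addition); then 5, THF, 0 → 23 °C
Reagents that add atoms: 2,3-dibromopropene, C=C(Br)CBr
Why: Grignard formation from the benzylic chloride (less Wurtz coupling than from the bromide) followed by allylic substitution on 2,3-dibromopropene, in which only the allylic bromide is displaced and the vinylic bromide is kept.

Step 3
Reactants: 7 1-(benzyloxy)-3-(3-bromobut-3-en-1-yl)benzene; 3 2,5-bis(benzyloxy)benzaldehyde
Product: 9 1-[2,5-bis(benzyloxy)phenyl]-4-[3-(benzyloxy)phenyl]-2-methylidenebutan-1-ol (racemic), via 4-[3-(benzyloxy)phenyl]but-1-en-2-yllithium 8 (not isolated)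
Conditions: t-BuLi (2.1 equiv), Et2O, −78 °C; then 3, THF, −78 → 0 °C; then H2O
Reagents that add atoms: none
Why: Bromine–lithium exchange of the 2-bromoalkene and 1,2-addition of the alkenyllithium to the aldehyde; the new carbinol stereocentre forms without control (racemic) and is removed by the oxidation in step 4.

Step 4
Reactants: 9 1-[2,5-bis(benzyloxy)phenyl]-4-[3-(benzyloxy)phenyl]-2-methylidenebutan-1-ol
Product: 10 1-[2,5-bis(benzyloxy)phenyl]-4-[3-(benzyloxy)phenyl]-2-methylidenebutan-1-one
Conditions: Dess–Martin periodinane (1.2 equiv), CH2Cl2, 0 → 23 °C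
Reagents that add atoms: none
Why: Dess–Martin oxidation of a secondary allylic and benzylic alcohol under mild, non-basic conditions that spare the benzyl ethers and the polymerization-prone α-methylene ketone, which is carried on without storage.

Step 5
Reactants: 10 1-[2,5-bis(benzyloxy)phenyl]-4-[3-(benzyloxy)phenyl]-2-methylidenebutan-1-one; 11 ethynylmagnesium bromide
Product: 12 3-[2,5-bis(benzyloxy)phenyl]-6-[3-(benzyloxy)phenyl]-4-methylidenehex-1-yn-3-ol (racemic)
Conditions: HC≡CMgBr (2 equiv), THF, −40 → 0 °C; then H2O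
Reagents that add atoms: ethynylmagnesium bromide, C#C[Mg]Br
Why: 1,2-Addition of an alkynyl Grignard reagent to the ketone, the small hard acetylide preferring the carbonyl carbon over the enone terminus; the tertiary carbinol centre forms racemic and is destroyed when ring A becomes aromatic in step 7.

Step 6
Reactants: 12 3-[2,5-bis(benzyloxy)phenyl]-6-[3-(benzyloxy)phenyl]-4-methylidenehex-1-yn-3-ol; 13 pivaloyl chloride
Product: 15 3-[2,5-bis(benzyloxy)phenyl]-6-[3-(benzyloxy)phenyl]-4-methylidenehex-1-yn-3-yl pivalate (racemic), via lithium tertiary alkoxide 14 (not isolated)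
Conditions: n-BuLi (1.0 equiv), THF, −78 °C; then PivCl (1.3 equiv), −78 → 23 °C; chromatography on Et3N-deactivated SiO2
Reagents that add atoms: pivaloyl chloride, CC(C)(C)C(Cl)=O
Why: O-Acylation of a lithium tertiary alkoxide with an acid chloride, in which one equivalent of base removes only the hydroxyl proton (far more acidic than the alkyne C–H) and the basic conditions avoid the acids that would ionize this carbinol; the stereocentre is untouched.

Step 7
Reactants: 15 3-[2,5-bis(benzyloxy)phenyl]-6-[3-(benzyloxy)phenyl]-4-methylidenehex-1-yn-3-yl pivalate; 16 carbon monoxide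
Product: 17 2',5'-bis(benzyloxy)-6-{2-[3-(benzyloxy)phenyl]ethyl}-4-hydroxy-[1,1'-biphenyl]-2-yl pivalate (ring A: C3 pivalate, C5 free phenol)
Conditions: [Rh(CO)2Cl]2 (5 mol %), CO (50 atm), toluene, 80 °C
Reagents that add atoms: carbon monoxide, [C-]#[O+]
Why: Monovalent rhodium binds the terminal alkyne, the pivalate carbonyl oxygen attacks the internal alkyne carbon and the old C–O bond breaks, which moves the ester from the future C2 to C3 and leaves a rhodium vinylcarbene at C4; metalla-electrocyclization onto the 1,1-disubstituted alkene gives a rhodacyclohexadiene bound at C4 and C6, CO inserts, reductive elimination forms the dienone and enolization gives the phenol. The closest known reaction type is the rhodium-catalysed five-plus-one cycloaddition of 3-acyloxy-1,4-enynes with CO to resorcinol monoesters. Ring A closes as a six-membered carbocycle by carbonylative joining of C4 and C6 through the new C5 (bonds C4–C5 and C5–C6) and then aromatizes. No stereocentre is created, and the racemic carbinol centre disappears. The step needs a 1,2- and not a 1,3-acyloxy shift, secured by the terminal alkyne, and CO insertion before C4–C6 closure, secured by CO pressure on a carbonyl-rich catalyst. Ionization of the tertiary benzylic ester is held back by the poorly leaving pivalate and by the non-polar, acid-free medium.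

Step 8
Reactants: 17 2',5'-bis(benzyloxy)-6-{2-[3-(benzyloxy)phenyl]ethyl}-4-hydroxy-[1,1'-biphenyl]-2-yl pivalate; 18 iodomethane
Product: 19 2',5'-bis(benzyloxy)-6-{2-[3-(benzyloxy)phenyl]ethyl}-4-methoxy-[1,1'-biphenyl]-2-yl pivalate
Conditions: MeI (3 equiv), K2CO3 (2 equiv), acetone, 45 °C
Reagents that add atoms: iodomethane, CI
Why: Williamson methylation of the only free phenol (C5–OH); the hindered aryl pivalate at C3 should be neither cleaved nor transferred under carbonate in acetone, so the two oxygens of ring A stay differentiated.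

Step 9
Reactants: 19 2',5'-bis(benzyloxy)-6-{2-[3-(benzyloxy)phenyl]ethyl}-4-methoxy-[1,1'-biphenyl]-2-yl pivalate
Product: 20 2',5'-bis(benzyloxy)-6-{2-[3-(benzyloxy)phenyl]ethyl}-4-methoxy-[1,1'-biphenyl]-2-ol
Conditions: NaOMe (3 equiv), MeOH/THF, 50 °C; then 1 M HCl to pH 6
Reagents that add atoms: none
Why: Transesterification of the aryl pivalate by methoxide, with the aryloxide as leaving group, frees the C3 phenol while benzyl and methyl aryl ethers are inert.

Step 10
Reactants: 20 2',5'-bis(benzyloxy)-6-{2-[3-(benzyloxy)phenyl]ethyl}-4-methoxy-[1,1'-biphenyl]-2-ol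
Product: 21 6-[2-(3-hydroxyphenyl)ethyl]-4-methoxy-[1,1'-biphenyl]-2,2',5'-triol (target)
Conditions: H2 (1 atm), Pd/C (10 wt %), EtOAc/MeOH, 23 °C
Reagents that add atoms: none
Why: Catalytic hydrogenolysis of the three benzyl aryl ethers over palladium on carbon; no other reducible group is present, and the neutral conditions suit the oxidation-prone hydroquinone.

Compound list

1 | 2,5-dihydroxybenzaldehyde | O=Cc1cc(O)ccc1O | starting material
2 | benzyl bromide | BrCc1ccccc1 | starting material
3 | 2,5-bis(benzyloxy)benzaldehyde | O=Cc1cc(OCc2ccccc2)ccc1OCc1ccccc1 | intermediate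
4 | 1-(benzyloxy)-3-(chloromethyl)benzene | ClCc1cccc(OCc2ccccc2)c1 | starting material
5 | 2,3-dibromopropene | C=C(Br)CBr | starting material
6 | 3-(benzyloxy)benzylmagnesium chloride | Cl[Mg]Cc1cccc(OCc2ccccc2)c1 | intermediate (not isolated)
7 | 1-(benzyloxy)-3-(3-bromobut-3-en-1-yl)benzene | C=C(Br)CCc1cccc(OCc2ccccc2)c1 | intermediate
8 | 4-[3-(benzyloxy)phenyl]but-1-en-2-yllithium | [Li]C(=C)CCc1cccc(OCc2ccccc2)c1 | intermediate (not isolated)
9 | 1-[2,5-bis(benzyloxy)phenyl]-4-[3-(benzyloxy)phenyl]-2-methylidenebutan-1-ol (racemic) | OC(C(=C)CCc1cccc(OCc2ccccc2)c1)c1cc(OCc2ccccc2)ccc1OCc1ccccc1 | intermediate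
10 | 1-[2,5-bis(benzyloxy)phenyl]-4-[3-(benzyloxy)phenyl]-2-methylidenebutan-1-one | O=C(C(=C)CCc1cccc(OCc2ccccc2)c1)c1cc(OCc2ccccc2)ccc1OCc1ccccc1 | intermediate
11 | ethynylmagnesium bromide | C#C[Mg]Br | starting material
12 | 3-[2,5-bis(benzyloxy)phenyl]-6-[3-(benzyloxy)phenyl]-4-methylidenehex-1-yn-3-ol (racemic) | C#CC(O)(C(=C)CCc1cccc(OCc2ccccc2)c1)c1cc(OCc2ccccc2)ccc1OCc1ccccc1 | intermediate
13 | pivaloyl chloride | CC(C)(C)C(Cl)=O | starting material
14 | lithium 3-[2,5-bis(benzyloxy)phenyl]-6-[3-(benzyloxy)phenyl]-4-methylidenehex-1-yn-3-olate (racemic) | [Li]OC(C#C)(C(=C)CCc1cccc(OCc2ccccc2)c1)c1cc(OCc2ccccc2)ccc1OCc1ccccc1 | intermediate (not isolated)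
15 | 3-[2,5-bis(benzyloxy)phenyl]-6-[3-(benzyloxy)phenyl]-4-methylidenehex-1-yn-3-yl pivalate (racemic) | C#CC(OC(=O)C(C)(C)C)(C(=C)CCc1cccc(OCc2ccccc2)c1)c1cc(OCc2ccccc2)ccc1OCc1ccccc1 | intermediate
16 | carbon monoxide | [C-]#[O+] | starting material
17 | 2',5'-bis(benzyloxy)-6-{2-[3-(benzyloxy)phenyl]ethyl}-4-hydroxy-[1,1'-biphenyl]-2-yl pivalate | CC(C)(C)C(=O)Oc1cc(O)cc(CCc2cccc(OCc3ccccc3)c2)c1-c1cc(OCc2ccccc2)ccc1OCc1ccccc1 | intermediate
18 | iodomethane | CI | starting material
19 | 2',5'-bis(benzyloxy)-6-{2-[3-(benzyloxy)phenyl]ethyl}-4-methoxy-[1,1'-biphenyl]-2-yl pivalate | COc1cc(CCc2cccc(OCc3ccccc3)c2)c(-c2cc(OCc3ccccc3)ccc2OCc2ccccc2)c(OC(=O)C(C)(C)C)c1 | intermediate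
20 | 2',5'-bis(benzyloxy)-6-{2-[3-(benzyloxy)phenyl]ethyl}-4-methoxy-[1,1'-biphenyl]-2-ol | COc1cc(O)c(-c2cc(OCc3ccccc3)ccc2OCc2ccccc2)c(CCc2cccc(OCc3ccccc3)c2)c1 | intermediate
21 | 6-[2-(3-hydroxyphenyl)ethyl]-4-methoxy-[1,1'-biphenyl]-2,2',5'-triol | COc1cc(O)c(-c2cc(O)ccc2O)c(CCc2cccc(O)c2)c1 | target

Total step count: 10. Longest linear sequence: 9 steps (steps 1, 3, 4, 5, 6, 7, 8, 9, 10; the branch through step 2 is equally long).

Steps most likely to fail

Step 7. What may go wrong: heterolysis of the tertiary benzylic C–O bond with return of the pivalate at the alkene terminus (allylic transposition), a 1,3- in place of the 1,2-acyloxy shift, or closure of the rhodacycle without CO insertion. Fallback (sets out from 7, comes back at 19): ring B is taken off the carbinol carbon, so that the same carbonylation runs on a secondary, non-benzylic ester, and is attached afterwards by cross-coupling. Alkenyllithium 8, made from 7 as in step 3, is formylated with DMF to 4-[3-(benzyloxy)phenyl]-2-methylidenebutanal F1. Addition of 11 gives 6-[3-(benzyloxy)phenyl]-4-methylidenehex-1-yn-3-ol F2, and acylation with 13 (pyridine, DMAP) gives 6-[3-(benzyloxy)phenyl]-4-methylidenehex-1-yn-3-yl pivalate F3. The conditions of step 7 should turn this into 3-{2-[3-(benzyloxy)phenyl]ethyl}-5-hydroxyphenyl pivalate F4. Bromination with NBS at low temperature is expected para to the free phenol, at C2 of ring A, to give 2-bromo-3-{2-[3-(benzyloxy)phenyl]ethyl}-5-hydroxyphenyl pivalate F5, and methylation as in step 8 gives 2-bromo-3-{2-[3-(benzyloxy)phenyl]ethyl}-5-methoxyphenyl pivalate F6. The coupling partner comes from bromohydroquinone: benzylation (BnBr, K2CO3, DMF) gives 2-bromo-1,4-bis(benzyloxy)benzene F7, and Miyaura borylation (bis(pinacolato)diboron, Pd(dppf)Cl2, KOAc, dioxane, 90 °C) gives 2-[2,5-bis(benzyloxy)phenyl]-4,4,5,5-tetramethyl-1,3,2-dioxaborolane F8. Suzuki–Miyaura coupling of F6 and F8 (Pd(OAc)2, SPhos, K3PO4, toluene/H2O, 90 °C) forms the bond from C2 to ring B and gives 19.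

Step 6. What may go wrong: slow or incomplete acylation of the crowded alkoxide by the bulky acid chloride, loss of acetylide from the alkoxide on warming (retro-addition to 10), or ionization of the ester during purification. Fallback (sets out from 12, comes back at 20): the small acetate takes the place of the pivalate and is put on the neutral alcohol by nucleophilic catalysis (Ac2O, Et3N, DMAP, CH2Cl2, 23 °C) to give 3-[2,5-bis(benzyloxy)phenyl]-6-[3-(benzyloxy)phenyl]-4-methylidenehex-1-yn-3-yl acetate F9. The carbonylation of step 7 should then give 2',5'-bis(benzyloxy)-6-{2-[3-(benzyloxy)phenyl]ethyl}-4-hydroxy-[1,1'-biphenyl]-2-yl acetate F10. Because an aryl acetate can pass to a neighbouring phenoxide under carbonate, the phenol is methylated under neutral Mitsunobu conditions (MeOH, PPh3, DIAD, THF) to 2',5'-bis(benzyloxy)-6-{2-[3-(benzyloxy)phenyl]ethyl}-4-methoxy-[1,1'-biphenyl]-2-yl acetate F11. K2CO3 in MeOH then cleaves the acetate and gives 20.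

Step 5. What may go wrong: conjugate addition to, or anionic oligomerization of, the α-methylene ketone in competition with carbonyl addition, and decay of the enone before it is used. Fallback (sets out from 3, comes back at 12): the two carbonyl additions are run in the reverse order, so that no enone is needed. Commercial lithium (trimethylsilyl)acetylide adds to 3 (THF, −78 °C) to give 1-[2,5-bis(benzyloxy)phenyl]-3-(trimethylsilyl)prop-2-yn-1-ol F12. MnO2 in CH2Cl2 oxidizes it to 1-[2,5-bis(benzyloxy)phenyl]-3-(trimethylsilyl)prop-2-yn-1-one F13. Alkenyllithium 8 (from 7 as in step 3) adds to the carbonyl group at −78 °C to give 3-[2,5-bis(benzyloxy)phenyl]-6-[3-(benzyloxy)phenyl]-4-methylidene-1-(trimethylsilyl)hex-1-yn-3-ol F14. K2CO3 in MeOH removes the silyl group and gives 12.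

Further compounds

F1 | step 7 | 4-[3-(benzyloxy)phenyl]-2-methylidenebutanal | O=CC(=C)CCc1cccc(OCc2ccccc2)c1
F2 | step 7 | 6-[3-(benzyloxy)phenyl]-4-methylidenehex-1-yn-3-ol (racemic) | C#CC(O)C(=C)CCc1cccc(OCc2ccccc2)c1
F3 | step 7 | 6-[3-(benzyloxy)phenyl]-4-methylidenehex-1-yn-3-yl pivalate (racemic) | C#CC(OC(=O)C(C)(C)C)C(=C)CCc1cccc(OCc2ccccc2)c1
F4 | step 7 | 3-{2-[3-(benzyloxy)phenyl]ethyl}-5-hydroxyphenyl pivalate | CC(C)(C)C(=O)Oc1cc(O)cc(CCc2cccc(OCc3ccccc3)c2)c1
F5 | step 7 | 2-bromo-3-{2-[3-(benzyloxy)phenyl]ethyl}-5-hydroxyphenyl pivalate | CC(C)(C)C(=O)Oc1cc(O)cc(CCc2cccc(OCc3ccccc3)c2)c1Br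
F6 | step 7 | 2-bromo-3-{2-[3-(benzyloxy)phenyl]ethyl}-5-methoxyphenyl pivalate | CC(C)(C)C(=O)Oc1cc(OC)cc(CCc2cccc(OCc3ccccc3)c2)c1Br
F7 | step 7 | 2-bromo-1,4-bis(benzyloxy)benzene | Brc1cc(OCc2ccccc2)ccc1OCc1ccccc1
F8 | step 7 | 2-[2,5-bis(benzyloxy)phenyl]-4,4,5,5-tetramethyl-1,3,2-dioxaborolane | CC1(C)OB(OC1(C)C)c1cc(OCc2ccccc2)ccc1OCc1ccccc1
F9 | step 6 | 3-[2,5-bis(benzyloxy)phenyl]-6-[3-(benzyloxy)phenyl]-4-methylidenehex-1-yn-3-yl acetate (racemic) | C#CC(OC(C)=O)(C(=C)CCc1cccc(OCc2ccccc2)c1)c1cc(OCc2ccccc2)ccc1OCc1ccccc1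
F10 | step 6 | 2',5'-bis(benzyloxy)-6-{2-[3-(benzyloxy)phenyl]ethyl}-4-hydroxy-[1,1'-biphenyl]-2-yl acetate | CC(=O)Oc1cc(O)cc(CCc2cccc(OCc3ccccc3)c2)c1-c1cc(OCc2ccccc2)ccc1OCc1ccccc1
F11 | step 6 | 2',5'-bis(benzyloxy)-6-{2-[3-(benzyloxy)phenyl]ethyl}-4-methoxy-[1,1'-biphenyl]-2-yl acetate | CC(=O)Oc1cc(OC)cc(CCc2cccc(OCc3ccccc3)c2)c1-c1cc(OCc2ccccc2)ccc1OCc1ccccc1
F12 | step 5 | 1-[2,5-bis(benzyloxy)phenyl]-3-(trimethylsilyl)prop-2-yn-1-ol (racemic) | OC(C#C[Si](C)(C)C)c1cc(OCc2ccccc2)ccc1OCc1ccccc1
F13 | step 5 | 1-[2,5-bis(benzyloxy)phenyl]-3-(trimethylsilyl)prop-2-yn-1-one | O=C(C#C[Si](C)(C)C)c1cc(OCc2ccccc2)ccc1OCc1ccccc1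
F14 | step 5 | 3-[2,5-bis(benzyloxy)phenyl]-6-[3-(benzyloxy)phenyl]-4-methylidene-1-(trimethylsilyl)hex-1-yn-3-ol (racemic) | C[Si](C)(C)C#CC(O)(C(=C)CCc1cccc(OCc2ccccc2)c1)c1cc(OCc2ccccc2)ccc1OCc1ccccc1
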